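Ring B is disconnected across C3′–C4′ and C5′–C6′. Its C2′ hydroxyl sits para to the benzyl-bearing C5′ and ortho to the bridge carbon C1′, exactly the pattern a 2-silyloxy-3-alkylbutadiene and an aryl vinyl ketone produce. One Diels–Alder reaction closes ring B as a cyclohexene enol silane and fixes the phenol oxygen, the C5′ aroyl carbon (the benzyl group at ketone level) and the ethylene bridge. The precursor is a silyl dienol ether whose C3 carries the complete ring-A phenethyl chain, derived from an α-methylene ketone, plus 4-benzyloxyphenyl vinyl ketone. Dehydrogenation, ionic deoxygenation and hydrogenolysis finish the synthesis.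

Key step: step 12

Abbreviation: ArA = 3-(benzyloxy)-2,6-bis[4-(benzyloxy)benzyl]-5-methoxyphenyl (ring A with its protected substituents).

Remark: the dienol ether is made as its tert-butyldimethylsilyl ether, which should survive chromatography as diene and as cycloadduct better than a trimethylsilyl analogue. The stereocentres of 11, 12, 17, 19 and 20 form as racemates and all disappear before the achiral target.

Step 1
Reactants: 1 (3,5-dimethoxyphenyl)acetic acid
Product: 2 (3-hydroxy-5-methoxyphenyl)acetic acid
Conditions: NaSEt, DMF, 140 °C; then aq. HCl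
Reagents that add atoms: none
Why: Thiolate-mediated SN2 demethylation of an aryl methyl ether should stop at the mono-phenol, because the phenoxide formed by the first cleavage deactivates the remaining ether toward a second attack.

Step 2
Reactants: 2 (3-hydroxy-5-methoxyphenyl)acetic acid
Product: 3 benzyl [3-(benzyloxy)-5-methoxyphenyl]acetate
Conditions: BnBr, K2CO3, DMF, 50 °C
Reagents that add atoms: benzyl bromide, BrCc1ccccc1
Why: Williamson O-benzylation of the phenoxide and alkylation of the carboxylate should proceed together, giving an ether and an ester that both tolerate the bromination and the organozinc coupling.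

Step 3
Reactants: 3 benzyl [3-(benzyloxy)-5-methoxyphenyl]acetate
Product: 4 benzyl [3-(benzyloxy)-2,6-dibromo-5-methoxyphenyl]acetate
Conditions: NBS (2.05 equiv), MeCN, 0 → 25 °C, dark
Reagents that add atoms: N-bromosuccinimide, O=C1CCC(=O)N1Br
Why: Electrophilic aromatic bromination should enter twice, at C2 and C6, each para to one alkoxy group and ortho to the other, as is usual for dihalogenation of 3,5-dialkoxybenzenes, while C4 between the two ethers reacts more slowly.

Step 4
Reactants: 4 benzyl [3-(benzyloxy)-2,6-dibromo-5-methoxyphenyl]acetate; 5 4-(benzyloxy)benzyl chloride (2.6 equiv)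
Product: 7 benzyl ArA-acetate, via 4-(benzyloxy)benzylzinc chloride 6 (not isolated)
Conditions: 5 (2.6 equiv), Zn dust (4 equiv), LiCl (2.6 equiv), THF, 25 °C; then 4 (1 equiv), Pd(OAc)2 (4 mol %), SPhos (8 mol %), THF, 25 → 50 °C
Reagents that add atoms: 4-(benzyloxy)benzyl chloride (second equivalent of 5), ClCc1ccc(OCc2ccccc2)cc1
Why: Zinc insertion into the benzylic chloride followed by a twofold Negishi sp2–sp3 coupling, which consumes two equivalents of benzylzinc reagent 6 per molecule of dibromide 4, should replace both bromines, since the palladium catalyst ligated by SPhos (2-dicyclohexylphosphino-2′,6′-dimethoxybiphenyl) handles di-ortho-substituted electron-rich aryl bromides and the benzylzinc reagent does not attack the ester.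

Step 5
Reactants: 7 benzyl ArA-acetate
Product: 8 2-ArA-ethanol
Conditions: LiAlH4, THF, 0 °C; aqueous work-up
Reagents that add atoms: none
Why: LiAlH4 reduction of the ester gives the primary alcohol, the aryl benzyl and methyl ethers being inert to hydride.

Step 6
Reactants: 8 2-ArA-ethanol
Product: 9 2-ArA-ethyl bromide
Conditions: CBr4, PPh3, CH2Cl2, 0 °C
Reagents that add atoms: carbon tetrabromide, BrC(Br)(Br)Br
Why: Appel reaction, in which the alkoxyphosphonium ion is displaced by bromide in an SN2 step at the unhindered primary carbon under neutral conditions.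

Step 7
Reactants: 9 2-ArA-ethyl bromide; 10 ethyl acetoacetate
Product: 11 racemic ethyl 2-acetyl-4-ArA-butanoate
Conditions: 10 (3 equiv), K2CO3, NaI (cat.), DMF, 50 °C
Reagents that add atoms: none
Why: Acetoacetic ester C-alkylation, in which the soft, weakly basic enolate should displace the primary halide (iodide catalysis) and not eliminate it; the new α-stereocentre forms racemic and is lost in step 8.

Step 8
Reactants: 11 racemic ethyl 2-acetyl-4-ArA-butanoate
Product: 13 3-methylidene-5-ArA-pentan-2-one, via β-keto acid 12 (not isolated)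
Conditions: KOH, H2O/MeOH/THF, 25 °C; then AcOH (to pH 5), Et2NH, 37% aq. CH2O, 25 → 45 °C
Reagents that add atoms: formaldehyde, C=O
Why: Ester hydrolysis followed by a decarboxylative Mannich methylenation, in which the β-keto acid adds through its doubly activated α-carbon to the iminium ion from CH2O and Et2NH and the adduct expels CO2 and the amine, places the methylene on C3 only.

Step 9
Reactants: 13 3-methylidene-5-ArA-pentan-2-one
Product: 14 2-(tert-butyldimethylsilyloxy)-3-(2-ArA-ethyl)buta-1,3-diene
Conditions: TBSOTf, Et3N, CH2Cl2, 0 °C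
Reagents that add atoms: tert-butyldimethylsilyl trifluoromethanesulfonate, CC(C)(C)[Si](C)(C)OS(=O)(=O)C(F)(F)F
Why: Soft enolization with O-silylation (silyl triflate and amine base) can only give the cross-conjugated 2-silyloxydiene, because the acetyl methyl is the sole α-position that bears hydrogens.

Step 10
Reactants: 15 4-(benzyloxy)benzaldehyde; 16 vinylmagnesium bromide
Product: 17 racemic 1-[4-(benzyloxy)phenyl]prop-2-en-1-ol
Conditions: THF, −20 → 0 °C; aqueous work-up
Reagents that add atoms: none
Why: Grignard 1,2-addition to the aldehyde gives the allylic benzylic alcohol, whose stereocentre forms racemic and is removed by the next oxidation.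

Step 11
Reactants: 17 racemic 1-[4-(benzyloxy)phenyl]prop-2-en-1-ol
Product: 18 1-[4-(benzyloxy)phenyl]prop-2-en-1-one
Conditions: MnO2 (activated, excess), CH2Cl2, 25 °C; used at once
Reagents that add atoms: none
Why: MnO2 oxidation of an allylic and benzylic alcohol under neutral heterogeneous conditions should give the polymerization-prone enone cleanly for immediate use.

Step 12
Reactants: 14 2-(tert-butyldimethylsilyloxy)-3-(2-ArA-ethyl)buta-1,3-diene; 18 1-[4-(benzyloxy)phenyl]prop-2-en-1-one
Product: 19 racemic 4-[4-(benzyloxy)benzoyl]-1-(tert-butyldimethylsilyloxy)-2-(2-ArA-ethyl)cyclohex-1-ene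
Conditions: 18 (1.5 equiv), BHT (cat.), toluene, 90 °C, sealed tube
Reagents that add atoms: none
Why: A concerted, asynchronous normal-electron-demand [4+2] cycloaddition between the HOMO of silyloxydiene 14 and the LUMO of enone 18; the closest known reaction type is the thermal Diels–Alder addition of 2-(trialkylsilyloxy)buta-1,3-dienes to alkyl or aryl vinyl ketones. Ring B closes as a six-membered carbocycle by an intermolecular suprafacial cycloaddition in which both new σ-bonds (C3′–C4′ and C5′–C6′) form at the diene termini, leaving the C1′=C2′ enol silane double bond. The single new stereocentre (C5′, bearing the aroyl group) arises without a controlling element as a racemate, which is acceptable because aromatization erases it. The selectivity needed is regiochemical: the silyloxy group on C2 puts the larger HOMO coefficient on the adjacent terminus, which bonds to the enone β-carbon, so the aroyl group should end 1,4 to the oxygen and 1,3 to the bridge, the weaker opposing bias of the C3 alkyl group being outweighed. An excess of freshly made 18 and a radical inhibitor offset polymerization of the dienophile, and the bulky silyl group should keep the adduct intact on isolation.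

Step 13
Reactants: 19 racemic 4-[4-(benzyloxy)benzoyl]-1-(tert-butyldimethylsilyloxy)-2-(2-ArA-ethyl)cyclohex-1-ene
Product: 21 [4-(benzyloxy)phenyl][3-(2-ArA-ethyl)-4-hydroxyphenyl]methanone, via cyclohexanone 20 (not isolated)
Conditions: TsOH·H2O (20 mol %), THF/H2O, 25 °C; solvent removed; then Pd(OCOCF3)2 (5 mol %), 2-(dimethylamino)pyridine (10 mol %), O2 (1 atm), DMSO, 80 °C
Reagents that add atoms: none
Why: Acid hydrolysis of the silyl enol ether releases cyclohexanone 20 (two unselective stereocentres, both destroyed), and palladium-catalysed aerobic dehydrogenation of cyclohexanones to phenols (two rounds of palladium enolate formation and β-hydride elimination, then tautomerization) should aromatize ring B, every order of the two dehydrogenations converging on the same phenol.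

Step 14
Reactants: 21 [4-(benzyloxy)phenyl][3-(2-ArA-ethyl)-4-hydroxyphenyl]methanone
Product: 22 4-[4-(benzyloxy)benzyl]-2-(2-ArA-ethyl)phenol
Conditions: Et3SiH (4 equiv), CF3CO2H, CH2Cl2, 0 → 25 °C
Reagents that add atoms: none
Why: Ionic hydrogenation, in which protonation of the diaryl ketone flanked by two para-oxygenated rings and two hydride transfers from the silane through the stabilized diarylmethyl cation should give the methylene, the excess silane also trapping any benzyl cation.

Step 15
Reactants: 22 4-[4-(benzyloxy)benzyl]-2-(2-ArA-ethyl)phenol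
Product: 23 4-(4-hydroxybenzyl)-2-{2-[3-hydroxy-2,6-bis(4-hydroxybenzyl)-5-methoxyphenyl]ethyl}phenol (CNP0134121.0)
Conditions: H2 (1 atm), 10% Pd/C, EtOAc/MeOH, 25 °C
Reagents that add atoms: none
Why: Catalytic hydrogenolysis cleaves the benzylic C–O bonds of the four aryl benzyl ethers, while the diarylmethane C–C bonds, the aryl methyl ether and the arenes are inert at room temperature and 1 atm.

Compound list
1 | (3,5-dimethoxyphenyl)acetic acid | COc1cc(OC)cc(CC(=O)O)c1 | starting material
2 | (3-hydroxy-5-methoxyphenyl)acetic acid | COc1cc(O)cc(CC(=O)O)c1 | intermediate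
3 | benzyl [3-(benzyloxy)-5-methoxyphenyl]acetate | COc1cc(CC(=O)OCc2ccccc2)cc(OCc2ccccc2)c1 | intermediate
4 | benzyl [3-(benzyloxy)-2,6-dibromo-5-methoxyphenyl]acetate | COc1cc(OCc2ccccc2)c(Br)c(CC(=O)OCc2ccccc2)c1Br | intermediate
5 | 4-(benzyloxy)benzyl chloride | ClCc1ccc(OCc2ccccc2)cc1 | starting material
6 | 4-(benzyloxy)benzylzinc chloride | Cl[Zn]Cc1ccc(OCc2ccccc2)cc1 | intermediate
7 | benzyl {3-(benzyloxy)-2,6-bis[4-(benzyloxy)benzyl]-5-methoxyphenyl}acetate (benzyl ArA-acetate) | O=C(Cc1c(Cc2ccc(OCc3ccccc3)cc2)c(OCc2ccccc2)cc(OC)c1Cc1ccc(OCc2ccccc2)cc1)OCc1ccccc1 | intermediate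
8 | 2-{3-(benzyloxy)-2,6-bis[4-(benzyloxy)benzyl]-5-methoxyphenyl}ethanol (2-ArA-ethanol) | OCCc1c(Cc2ccc(OCc3ccccc3)cc2)c(OCc2ccccc2)cc(OC)c1Cc1ccc(OCc2ccccc2)cc1 | intermediate
9 | 1-(benzyloxy)-2,4-bis[4-(benzyloxy)benzyl]-3-(2-bromoethyl)-5-methoxybenzene (2-ArA-ethyl bromide) | BrCCc1c(Cc2ccc(OCc3ccccc3)cc2)c(OCc2ccccc2)cc(OC)c1Cc1ccc(OCc2ccccc2)cc1 | intermediate
10 | ethyl acetoacetate | CCOC(=O)CC(C)=O | starting material
11 | ethyl 2-acetyl-4-ArA-butanoate (racemic) | CCOC(=O)C(CCc1c(Cc2ccc(OCc3ccccc3)cc2)c(OCc2ccccc2)cc(OC)c1Cc1ccc(OCc2ccccc2)cc1)C(C)=O | intermediate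
12 | 2-acetyl-4-ArA-butanoic acid (racemic) | OC(=O)C(CCc1c(Cc2ccc(OCc3ccccc3)cc2)c(OCc2ccccc2)cc(OC)c1Cc1ccc(OCc2ccccc2)cc1)C(C)=O | intermediate
13 | 3-methylidene-5-ArA-pentan-2-one | CC(=O)C(=C)CCc1c(Cc2ccc(OCc3ccccc3)cc2)c(OCc2ccccc2)cc(OC)c1Cc1ccc(OCc2ccccc2)cc1 | intermediate
14 | 2-(tert-butyldimethylsilyloxy)-3-(2-ArA-ethyl)buta-1,3-diene | C=C(O[Si](C)(C)C(C)(C)C)C(=C)CCc1c(Cc2ccc(OCc3ccccc3)cc2)c(OCc2ccccc2)cc(OC)c1Cc1ccc(OCc2ccccc2)cc1 | intermediate
15 | 4-(benzyloxy)benzaldehyde | O=Cc1ccc(OCc2ccccc2)cc1 | starting material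
16 | vinylmagnesium bromide | C=C[Mg]Br | starting material
17 | 1-[4-(benzyloxy)phenyl]prop-2-en-1-ol (racemic) | C=CC(O)c1ccc(OCc2ccccc2)cc1 | intermediate
18 | 1-[4-(benzyloxy)phenyl]prop-2-en-1-one | C=CC(=O)c1ccc(OCc2ccccc2)cc1 | intermediate
19 | 4-[4-(benzyloxy)benzoyl]-1-(tert-butyldimethylsilyloxy)-2-(2-ArA-ethyl)cyclohex-1-ene (racemic) | CC(C)(C)[Si](C)(C)OC1=C(CCc2c(Cc3ccc(OCc4ccccc4)cc3)c(OCc3ccccc3)cc(OC)c2Cc2ccc(OCc3ccccc3)cc2)CC(C(=O)c2ccc(OCc3ccccc3)cc2)CC1 | intermediate
20 | 4-[4-(benzyloxy)benzoyl]-2-(2-ArA-ethyl)cyclohexanone (racemic, mixture of diastereomers) | O=C1CCC(C(=O)c2ccc(OCc3ccccc3)cc2)CC1CCc1c(Cc2ccc(OCc3ccccc3)cc2)c(OCc2ccccc2)cc(OC)c1Cc1ccc(OCc2ccccc2)cc1 | intermediate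
21 | [4-(benzyloxy)phenyl][3-(2-ArA-ethyl)-4-hydroxyphenyl]methanone | O=C(c1ccc(OCc2ccccc2)cc1)c1ccc(O)c(CCc2c(Cc3ccc(OCc4ccccc4)cc3)c(OCc3ccccc3)cc(OC)c2Cc2ccc(OCc3ccccc3)cc2)c1 | intermediate
22 | 4-[4-(benzyloxy)benzyl]-2-(2-ArA-ethyl)phenol | Oc1ccc(Cc2ccc(OCc3ccccc3)cc2)cc1CCc1c(Cc2ccc(OCc3ccccc3)cc2)c(OCc2ccccc2)cc(OC)c1Cc1ccc(OCc2ccccc2)cc1 | intermediate
23 | 4-(4-hydroxybenzyl)-2-{2-[3-hydroxy-2,6-bis(4-hydroxybenzyl)-5-methoxyphenyl]ethyl}phenol (CNP0134121.0) | COc1cc(O)c(Cc2ccc(O)cc2)c(CCc2cc(Cc3ccc(O)cc3)ccc2O)c1Cc1ccc(O)cc1 | target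

Total step count: 15. Longest linear sequence: 13 (steps 1–9 and 12–15); steps 10–11 form the two-step dienophile branch.

Steps most likely to fail

Step 12. The cycloaddition may lose regiocontrol, because the C3 alkyl group opposes the directing effect of the silyloxy group, and the aryl vinyl ketone may polymerize or dimerize by hetero-Diels–Alder reaction faster than it is consumed. The fallback makes the same two bonds one after the other by polar chemistry, where the polarity of the partners dictates the connectivity. It sets out from diene 14 and enone 18. A Mukaiyama–Michael addition (TiCl4, CH2Cl2, −78 °C, aqueous work-up) joins the silyloxy-bearing diene terminus to the enone β-carbon and should give the open-chain 1-[4-(benzyloxy)phenyl]-6-methylidene-8-ArA-octane-1,5-dione F1. Cs2CO3 in dilute MeCN should then close ring B by 6-endo-trig intramolecular Michael addition of the aryl ketone enolate to the α-methylene ketone. This gives cyclohexanone 20, where the route is rejoined at the dehydrogenation stage of step 13.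

Step 13. The dehydrogenation may stall at the cyclohexenone stage, the catalyst may be deactivated by the polyether substrate, or the electron-rich diarylmethane positions of ring A may be oxidized at 80 °C under O2. The fallback raises the oxidation level of the dienophile so that only one mild two-electron oxidation is needed. It sets out from aldehyde 15. Ethynylmagnesium bromide (THF, 0 °C) should give racemic 1-[4-(benzyloxy)phenyl]prop-2-yn-1-ol F2, and MnO2 (CH2Cl2, 25 °C) the ynone 1-[4-(benzyloxy)phenyl]prop-2-yn-1-one F3. Diels–Alder addition of F3 to diene 14 (toluene, 80 °C), with the same regiochemical preference, should give [4-(benzyloxy)phenyl][4-(tert-butyldimethylsilyloxy)-5-(2-ArA-ethyl)cyclohexa-1,4-dien-1-yl]methanone F4. Chloranil (toluene, 25 °C) should remove two hydrogens from this 1,4-diene to give the aryl silyl ether [4-(benzyloxy)phenyl][4-(tert-butyldimethylsilyloxy)-3-(2-ArA-ethyl)phenyl]methanone F5. Bu4NF (THF, 0 °C) then frees the phenol, and the route is rejoined at compound 21.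

Step 8. The saponification may be accompanied by retro-Claisen cleavage, the β-keto acid may decarboxylate before it meets the iminium ion, and the amine may add back to the enone. The fallback installs the methylene by olefination and sets out from bromide 9. C-alkylation of the sodium salt of dimethyl (2-oxopropyl)phosphonate (NaH, NaI, DMF, 50 °C) should give racemic dimethyl (5-ArA-2-oxopentan-3-yl)phosphonate F6. A Horner–Wadsworth–Emmons reaction with aqueous formaldehyde (K2CO3, THF/H2O, 25 °C) then returns the route to α-methylene ketone 13.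

Further compounds
F1 | step 12 | 1-[4-(benzyloxy)phenyl]-6-methylidene-8-ArA-octane-1,5-dione | O=C(CCCC(=O)C(=C)CCc1c(Cc2ccc(OCc3ccccc3)cc2)c(OCc2ccccc2)cc(OC)c1Cc1ccc(OCc2ccccc2)cc1)c1ccc(OCc2ccccc2)cc1
F2 | step 13 | 1-[4-(benzyloxy)phenyl]prop-2-yn-1-ol (racemic) | C#CC(O)c1ccc(OCc2ccccc2)cc1
F3 | step 13 | 1-[4-(benzyloxy)phenyl]prop-2-yn-1-one | C#CC(=O)c1ccc(OCc2ccccc2)cc1
F4 | step 13 | [4-(benzyloxy)phenyl][4-(tert-butyldimethylsilyloxy)-5-(2-ArA-ethyl)cyclohexa-1,4-dien-1-yl]methanone | CC(C)(C)[Si](C)(C)OC1=C(CCc2c(Cc3ccc(OCc4ccccc4)cc3)c(OCc3ccccc3)cc(OC)c2Cc2ccc(OCc3ccccc3)cc2)CC(C(=O)c2ccc(OCc3ccccc3)cc2)=CC1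
F5 | step 13 | [4-(benzyloxy)phenyl][4-(tert-butyldimethylsilyloxy)-3-(2-ArA-ethyl)phenyl]methanone | CC(C)(C)[Si](C)(C)Oc1ccc(C(=O)c2ccc(OCc3ccccc3)cc2)cc1CCc1c(Cc2ccc(OCc3ccccc3)cc2)c(OCc2ccccc2)cc(OC)c1Cc1ccc(OCc2ccccc2)cc1
F6 | step 8 | dimethyl (5-ArA-2-oxopentan-3-yl)phosphonate (racemic) | COP(=O)(OC)C(CCc1c(Cc2ccc(OCc3ccccc3)cc2)c(OCc2ccccc2)cc(OC)c1Cc1ccc(OCc2ccccc2)cc1)C(C)=O
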